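Ring C of the flavonol is cut between C3 and C4, the two adjacent oxygen-bearing carbons of the pyranone. Both are traced back to aldehyde carbons that are already tied together through C4a–C8a–O1–C2, so one reductive ketyl coupling forms the C3–C4 bond and closes ring C as a flavan-3,4-diol whose stereochemistry is irrelevant. The precursor is a racemic dialdehyde: a fully methylated salicylaldehyde ether carrying, on O1, the CH(aryl)–CHO unit derived from 2,5-dimethoxyphenylacetic acid. Double oxidation of the diol gives the flavonol directly; 3-O-methylation and chelation-directed 5-O-demethylation finish the achiral target.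

Key step: step 8

Remark on stereochemistry: the target has no stereocentre and is a single achiral compound, so no enantiocontrol is needed; every chiral intermediate is carried as the racemate.
Assumption: 1,2,3,4-tetramethoxybenzene is taken as a purchasable arene.

Step 1
Reactants: 1 1,2,3,4-tetramethoxybenzene
Product: 4 2,3,4,5-tetramethoxyphenol, via aryllithium 2 (not isolated), via dimethyl arylboronate 3 (not isolated)
Conditions: n-BuLi, TMEDA, THF, 0 °C; B(OMe)3, −78 °C → rt; then AcOH, 30% H2O2, 0 °C → rt
Reagents that add atoms: hydrogen peroxide, OO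
Why: Directed ortho-lithiation can only take place at the two equivalent ring C–H positions, each flanked by a methoxy group, and borylation followed by peroxide oxidation (boron-to-oxygen aryl migration) should turn the C–Li bond into the phenol C–O bond.

Step 2
Reactants: 4 2,3,4,5-tetramethoxyphenol
Product: 5 2-hydroxy-3,4,5,6-tetramethoxybenzaldehyde
Conditions: MgCl2, Et3N, (CH2O)n, MeCN, reflux; then 1 M HCl
Reagents that add atoms: paraformaldehyde (as formaldehyde), C=O
Why: Magnesium-phenoxide-directed ortho-formylation (Casnati–Skattebøl reaction) can only enter the single free ring position, which lies ortho to the hydroxyl, so the regiochemistry is fixed by the substrate.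

Step 3
Reactants: 6 2,5-dimethoxyphenylacetic acid
Product: 7 methyl 2-(2,5-dimethoxyphenyl)acetate
Conditions: MeOH, cat. H2SO4, reflux
Reagents that add atoms: methanol, CO
Why: Fischer esterification in excess methanol should drive the acid to its methyl ester and leaves the aryl methyl ethers untouched.

Step 4
Reactants: 7 methyl 2-(2,5-dimethoxyphenyl)acetate
Product: 10 methyl 2-bromo-2-(2,5-dimethoxyphenyl)acetate (racemic), via lithium enolate 8 (not isolated), via silyl ketene acetal 9 (not isolated)
Conditions: LiHMDS, THF, −78 °C; TMSCl; then NBS, −78 → 0 °C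
Reagents that add atoms: N-bromosuccinimide, O=C1CCC(=O)N1Br
Why: α-Bromination of an ester through its silyl ketene acetal puts bromine on the nucleophilic α-carbon at low temperature much faster than NBS can attack the dimethoxyarene ring, which avoids the ring bromination that radical or acidic conditions would risk; the new stereocentre is formed as the racemate.

Step 5
Reactants: 5 2-hydroxy-3,4,5,6-tetramethoxybenzaldehyde; 10 methyl 2-bromo-2-(2,5-dimethoxyphenyl)acetate (racemic)
Product: 11 methyl 2-(2,5-dimethoxyphenyl)-2-(2-formyl-3,4,5,6-tetramethoxyphenoxy)acetate (racemic)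
Conditions: K2CO3, DMF, rt
Reagents that add atoms: none
Why: Williamson ether synthesis, in which the phenoxide of 5 displaces bromide by SN2 from a secondary carbon activated by both the aryl and the ester group, while the mild carbonate base at room temperature should keep an intramolecular aldol onto the hindered, electron-rich aldehyde from competing.

Step 6
Reactants: 11 methyl 2-(2,5-dimethoxyphenyl)-2-(2-formyl-3,4,5,6-tetramethoxyphenoxy)acetate (racemic)
Product: 12 2-(2,5-dimethoxyphenyl)-2-[2-(hydroxymethyl)-3,4,5,6-tetramethoxyphenoxy]ethan-1-ol (racemic)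
Conditions: LiAlH4, THF, 0 °C; Rochelle salt work-up
Reagents that add atoms: none
Why: Hydride reduction with LiAlH4 takes both the aldehyde and the ester to primary alcohols while the aryl ether bonds are inert, giving a stable, purifiable diol as the storage form of the sensitive dialdehyde.

Step 7
Reactants: 12 2-(2,5-dimethoxyphenyl)-2-[2-(hydroxymethyl)-3,4,5,6-tetramethoxyphenoxy]ethan-1-ol (racemic)
Product: 13 2-[1-(2,5-dimethoxyphenyl)-2-oxoethoxy]-3,4,5,6-tetramethoxybenzaldehyde (racemic)
Conditions: DMP, NaHCO3, CH2Cl2, 0 °C → rt; crude product dried and used at once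
Reagents that add atoms: none
Why: Dess–Martin oxidation converts both primary carbinols to aldehydes without over-oxidation and without the amine base that could enolise the new α-aryloxy-α-aryl aldehyde, and closure of the intermediate hydroxy aldehyde to a seven-membered lactol on a hindered aryl aldehyde is unfavourable, so lactone formation should stay minor.

Step 8
Reactants: 13 2-[1-(2,5-dimethoxyphenyl)-2-oxoethoxy]-3,4,5,6-tetramethoxybenzaldehyde (racemic)
Product: 14 2-(2,5-dimethoxyphenyl)-5,6,7,8-tetramethoxychromane-3,4-diol (racemic mixture of diastereomers)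
Conditions: SmI2 (2.5 equiv), t-BuOH, THF, −78 °C, slow addition of 13 at high dilution; aq. NH4Cl
Reagents that add atoms: none
Why: SmI2 transfers one electron to the conjugated aryl aldehyde, the more easily reduced carbonyl, and the samarium(III)-bound ketyl carbon (C4) adds to the chelated aliphatic aldehyde carbon (C3), after which a second electron and protonation by t-BuOH should deliver the diol. The closest known reaction type is the samarium diiodide intramolecular pinacol coupling of 1,6-dialdehydes to six-membered cyclic 1,2-diols. Ring C closes in the 6-exo-trig mode, the C3 carbonyl oxygen remaining outside the new ring. The two new stereocentres at C3 and C4 are governed by the samarium chelate bridging both oxygens (cis-diol expected to predominate) and by the existing C2 aryl group, but no control is required because C2, C3 and C4 all become planar in step 9. The selectivity needed is ketyl formation at the aryl aldehyde in preference to two-electron reduction of the α-aryloxy aliphatic aldehyde, which would expel the phenoxide and sever the tether; the less negative reduction potential of the conjugated aldehyde, the absence of HMPA, the low temperature and the slow addition at high dilution should secure it.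

Step 9
Reactants: 14 2-(2,5-dimethoxyphenyl)-5,6,7,8-tetramethoxychromane-3,4-diol (racemic mixture of diastereomers)
Product: 16 2-(2,5-dimethoxyphenyl)-3-hydroxy-5,6,7,8-tetramethoxy-4H-chromen-4-one, via chromane-3,4-dione 15 (not isolated)
Conditions: IBX (2.5–3 equiv), DMSO, rt
Reagents that add atoms: none
Why: Hypervalent-iodine oxidation with IBX converts both secondary carbinols of a 1,2-diol to carbonyls without glycol cleavage, and the resulting 3,4-dione, whose C2–H is flanked by the aryl group, O1 and the C3 carbonyl, should tautomerise to the conjugated, hydrogen-bonded 3-hydroxychromone, which removes all three stereocentres.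

Step 10
Reactants: 16 2-(2,5-dimethoxyphenyl)-3-hydroxy-5,6,7,8-tetramethoxy-4H-chromen-4-one
Product: 17 2-(2,5-dimethoxyphenyl)-3,5,6,7,8-pentamethoxy-4H-chromen-4-one
Conditions: MeI, K2CO3, acetone, reflux
Reagents that add atoms: iodomethane, CI
Why: Williamson O-methylation of the acidic enolic 3-hydroxyl, the only free hydroxyl in the molecule, is standard flavonol chemistry and has no competing site.

Step 11
Reactants: 17 2-(2,5-dimethoxyphenyl)-3,5,6,7,8-pentamethoxy-4H-chromen-4-one
Product: 18 Grantioidinin, 2-(2,5-dimethoxyphenyl)-5-hydroxy-3,6,7,8-tetramethoxy-4H-chromen-4-one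
Conditions: BCl3 (1.2–1.5 equiv), CH2Cl2, −78 → 0 °C; then H2O
Reagents that add atoms: none
Why: Lewis-acid ether cleavage directed by chelation, in which boron binds the C4 carbonyl and the peri C5 methoxy oxygen in a six-membered chelate so that chloride removes only that methyl group at low temperature, while the other six methyl ethers, which cannot form this chelate (O3 only a strained five-membered one), should persist.

Compound list
1 | 1,2,3,4-tetramethoxybenzene | COc1ccc(OC)c(OC)c1OC | starting material
2 | (2,3,4,5-tetramethoxyphenyl)lithium | [Li]c1cc(OC)c(OC)c(OC)c1OC | intermediate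
3 | dimethyl (2,3,4,5-tetramethoxyphenyl)boronate | COB(OC)c1cc(OC)c(OC)c(OC)c1OC | intermediate
4 | 2,3,4,5-tetramethoxyphenol | Oc1cc(OC)c(OC)c(OC)c1OC | intermediate
5 | 2-hydroxy-3,4,5,6-tetramethoxybenzaldehyde | O=Cc1c(O)c(OC)c(OC)c(OC)c1OC | intermediate
6 | 2,5-dimethoxyphenylacetic acid | COc1ccc(OC)c(CC(=O)O)c1 | starting material
7 | methyl 2-(2,5-dimethoxyphenyl)acetate | COC(=O)Cc1cc(OC)ccc1OC | intermediate
8 | lithium enolate of 7, lithium 2-(2,5-dimethoxyphenyl)-1-methoxyethen-1-olate | [Li]OC(OC)=Cc1cc(OC)ccc1OC | intermediate
9 | silyl ketene acetal of 7, [2-(2,5-dimethoxyphenyl)-1-methoxyethenyl]oxy(trimethyl)silane (E/Z mixture) | COC(O[Si](C)(C)C)=Cc1cc(OC)ccc1OC | intermediate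
10 | methyl 2-bromo-2-(2,5-dimethoxyphenyl)acetate (racemic) | COC(=O)C(Br)c1cc(OC)ccc1OC | intermediate
11 | methyl 2-(2,5-dimethoxyphenyl)-2-(2-formyl-3,4,5,6-tetramethoxyphenoxy)acetate (racemic) | COC(=O)C(Oc1c(C=O)c(OC)c(OC)c(OC)c1OC)c1cc(OC)ccc1OC | intermediate
12 | 2-(2,5-dimethoxyphenyl)-2-[2-(hydroxymethyl)-3,4,5,6-tetramethoxyphenoxy]ethan-1-ol (racemic) | OCC(Oc1c(CO)c(OC)c(OC)c(OC)c1OC)c1cc(OC)ccc1OC | intermediate
13 | 2-[1-(2,5-dimethoxyphenyl)-2-oxoethoxy]-3,4,5,6-tetramethoxybenzaldehyde (racemic) | O=CC(Oc1c(C=O)c(OC)c(OC)c(OC)c1OC)c1cc(OC)ccc1OC | intermediate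
14 | 2-(2,5-dimethoxyphenyl)-5,6,7,8-tetramethoxychromane-3,4-diol (racemic mixture of diastereomers) | COc1ccc(OC)c(C2Oc3c(OC)c(OC)c(OC)c(OC)c3C(O)C2O)c1 | intermediate
15 | 2-(2,5-dimethoxyphenyl)-5,6,7,8-tetramethoxychromane-3,4-dione (racemic) | COc1ccc(OC)c(C2Oc3c(OC)c(OC)c(OC)c(OC)c3C(=O)C2=O)c1 | intermediate
16 | 2-(2,5-dimethoxyphenyl)-3-hydroxy-5,6,7,8-tetramethoxy-4H-chromen-4-one | COc1ccc(OC)c(-c2oc3c(OC)c(OC)c(OC)c(OC)c3c(=O)c2O)c1 | intermediate
17 | 2-(2,5-dimethoxyphenyl)-3,5,6,7,8-pentamethoxy-4H-chromen-4-one | COc1ccc(OC)c(-c2oc3c(OC)c(OC)c(OC)c(OC)c3c(=O)c2OC)c1 | intermediate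
18 | Grantioidinin, 2-(2,5-dimethoxyphenyl)-5-hydroxy-3,6,7,8-tetramethoxy-4H-chromen-4-one (achiral) | COc1ccc(OC)c(-c2oc3c(OC)c(OC)c(OC)c(O)c3c(=O)c2OC)c1 | target

Total step count: 11. Longest linear sequence: 9 steps (steps 1, 2, 5–11 from 1; equally steps 3–11 from 6).

Steps most likely to fail

Step 8. The reduction may go wrong in two ways: two-electron reduction at the aliphatic carbonyl with expulsion of the phenoxide, which severs the tether, or plain reduction of the aryl aldehyde to the benzylic alcohol without C–C bond formation. The fallback gives up the reductive closure and builds the chromone by the established acylation, acyl-transfer and cyclodehydration sequence. It sets out from phenol 4 and comes back to the route at 17. Fries-type C-acylation of 4 with methoxyacetic acid in BF3·OEt2 at the single free ortho position should give 1-(2-hydroxy-3,4,5,6-tetramethoxyphenyl)-2-methoxyethan-1-one F1. O-Acylation with 2,5-dimethoxybenzoyl chloride in pyridine should give 3,4,5,6-tetramethoxy-2-(2-methoxyacetyl)phenyl 2,5-dimethoxybenzoate F2. Baker–Venkataraman rearrangement (KOH, pyridine, 50 °C) should give 1-(2,5-dimethoxyphenyl)-3-(2-hydroxy-3,4,5,6-tetramethoxyphenyl)-2-methoxypropane-1,3-dione F3. Cyclodehydration (cat. H2SO4, AcOH, heat) should then give 17, leaving only step 11.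

Step 7. The double oxidation may over-oxidise through a cyclic hemiacetal to a lactone, or the α-aryloxy aldehyde may enolise and undergo intramolecular aldol during work-up. The fallback avoids any oxidation by keeping the aryl aldehyde masked while the ester is reduced only to the aldehyde level. It sets out from 11 and comes back at 13. Acetalisation of 11 (HC(OMe)3, MeOH, cat. p-TsOH, rt) should give methyl 2-[2-(dimethoxymethyl)-3,4,5,6-tetramethoxyphenoxy]-2-(2,5-dimethoxyphenyl)acetate F4. Partial reduction with DIBAL-H in CH2Cl2 at −78 °C, where the α-aryloxy ester forms a stable chelated hemiacetal aluminate, should give 2-[2-(dimethoxymethyl)-3,4,5,6-tetramethoxyphenoxy]-2-(2,5-dimethoxyphenyl)acetaldehyde F5. Mild hydrolysis of the very labile electron-rich aryl acetal (PPTS, wet acetone, rt) should release 13 under non-basic conditions for immediate use in step 8.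

Step 9. Oxidative cleavage of the C3–C4 glycol, ionisation at the electron-rich benzylic C4 carbinol, or further oxidation of the enolic product may compete with the twofold carbinol oxidation. The fallback separates the two oxidation levels using classical flavonoid reactions. It sets out from 14 and comes back at 16. Selective dehydrogenation of the activated benzylic C4 carbinol with DDQ (dioxane, rt) should give the dihydroflavonol 2-(2,5-dimethoxyphenyl)-3-hydroxy-5,6,7,8-tetramethoxychroman-4-one F6. Dehydrogenation of F6 with I2 and KOAc in AcOH at reflux (α-iodination and elimination) should give 16.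

Further compounds
F1 | step 8 | 1-(2-hydroxy-3,4,5,6-tetramethoxyphenyl)-2-methoxyethan-1-one | COCC(=O)c1c(O)c(OC)c(OC)c(OC)c1OC
F2 | step 8 | 3,4,5,6-tetramethoxy-2-(2-methoxyacetyl)phenyl 2,5-dimethoxybenzoate | COCC(=O)c1c(OC(=O)c2cc(OC)ccc2OC)c(OC)c(OC)c(OC)c1OC
F3 | step 8 | 1-(2,5-dimethoxyphenyl)-3-(2-hydroxy-3,4,5,6-tetramethoxyphenyl)-2-methoxypropane-1,3-dione (racemic) | COC(C(=O)c1cc(OC)ccc1OC)C(=O)c1c(O)c(OC)c(OC)c(OC)c1OC
F4 | step 7 | methyl 2-[2-(dimethoxymethyl)-3,4,5,6-tetramethoxyphenoxy]-2-(2,5-dimethoxyphenyl)acetate (racemic) | COC(=O)C(Oc1c(C(OC)OC)c(OC)c(OC)c(OC)c1OC)c1cc(OC)ccc1OC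
F5 | step 7 | 2-[2-(dimethoxymethyl)-3,4,5,6-tetramethoxyphenoxy]-2-(2,5-dimethoxyphenyl)acetaldehyde (racemic) | O=CC(Oc1c(C(OC)OC)c(OC)c(OC)c(OC)c1OC)c1cc(OC)ccc1OC
F6 | step 9 | 2-(2,5-dimethoxyphenyl)-3-hydroxy-5,6,7,8-tetramethoxychroman-4-one (racemic mixture of diastereomers) | COc1ccc(OC)c(C2Oc3c(OC)c(OC)c(OC)c(OC)c3C(=O)C2O)c1
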